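## Retrosynthetic overview

1. Target 30 ⇐ acetylation of the 1β-hydroxyl and thermal loss of SO2 from a 3-sulfolene (masked 12E,14-diene) ⇐ 1β,8α-diol 28 ⇐ radical (MHAT) hydration of the 8(17)-alkene and reduction of a C1 ketone ⇐ bicyclic 1α-alcohol 15, esterified at C18 with icosanoic acid 23 (built from oct-1-yne, 1,6-dibromohexane and hex-5-ynoic acid).
2. Key step: Cp2TiCl-induced radical bicyclization of the open-chain epoxy dienol 13. The tertiary C4 radical from a racemic 2,2-disubstituted epoxide forms C4–C5 (ring A first), then the C10 radical forms C9–C10 (ring B). The C1 carbinol is the only stereocontrol element.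
3. 13 ⇐ C1–C10 bond by catalytic asymmetric alkenylzinc addition of alkyne 10 to epoxy aldehyde 2; 10 ⇐ 3-methyl-3-sulfolene 8 + allylic bromide 7 ⇐ carboalumination of hepta-1,5-diyne 3.

Assumption: hepta-1,5-diyne and 4-methylpent-4-enal are bought; labdane numbering is used throughout, also for the open-chain precursors (C17 on C8, C18 = 4α-CH2O, C19 = 4β-CH3, C20 on C10).

## Route

Step 1
Reactants: 1 4-methylpent-4-enal
Product: 2 3-(2-methyloxiran-2-yl)propanal
Conditions: dimethyldioxirane (1.0 equiv), acetone, 0 °C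
Reagents that add atoms: dimethyldioxirane, CC1(C)OO1
Why: Electrophilic epoxidation of the electron-rich 1,1-disubstituted alkene by the dioxirane is much faster than oxidation of the aldehyde; the epoxide carbon is left racemic on purpose because it becomes a planar radical in step 6.

Step 2
Reactants: 3 hepta-1,5-diyne
Product: 6 (2E)-3-methyloct-2-en-6-yn-1-ol, via alkenyldimethylalane 4 (not isolated), via lithium alanate 5 (not isolated)
Conditions: Me3Al, Cp2ZrCl2 (20 mol %), ClCH2CH2Cl, rt; n-BuLi, THF, 0 °C; (CH2O)n, rt; aq. HCl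
Reagents that add atoms: trimethylaluminium, C[Al](C)C; formaldehyde (as paraformaldehyde), C=O
Why: Negishi zirconium-catalysed carboalumination adds CH3 and Al syn across the terminal alkyne only (the internal alkyne is far slower), which fixes the 2E geometry, and the alanate is hydroxymethylated with retention.

Step 3
Reactants: 6 (2E)-3-methyloct-2-en-6-yn-1-ol
Product: 7 (2E)-1-bromo-3-methyloct-2-en-6-yne
Conditions: PBr3 (0.4 equiv), Et2O, −10 °C
Reagents that add atoms: phosphorus tribromide, BrP(Br)Br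
Why: SN2 bromination of the primary allylic alcohol at low temperature proceeds without allylic transposition or loss of the E geometry.

Step 4
Reactants: 7 (2E)-1-bromo-3-methyloct-2-en-6-yne; 8 3-methyl-2,5-dihydrothiophene 1,1-dioxide (3-methyl-3-sulfolene)
Product: 10 3-methyl-2-[(2E)-3-methyloct-2-en-6-yn-1-yl]-2,5-dihydrothiophene 1,1-dioxide, via 2-lithiosulfolene 9 (not isolated)
Conditions: LiN(SiMe3)2 added to 7 + 8, THF/HMPA, −78 °C
Reagents that add atoms: none
Why: Chou-type sulfolene alkylation, in which the base deprotonates C2 next to the methyl-bearing carbon in the presence of the electrophile so that the carbanion is alkylated before it ring-opens; the product is a masked (E)-diene whose new C12 centre is racemic and is destroyed in step 13.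

Step 5
Reactants: 10 3-methyl-2-[(2E)-3-methyloct-2-en-6-yn-1-yl]-2,5-dihydrothiophene 1,1-dioxide; 2 3-(2-methyloxiran-2-yl)propanal
Product: 13 (3S,4E,8E)-4,8-dimethyl-1-(2-methyloxiran-2-yl)-10-(3-methyl-1,1-dioxo-2,5-dihydrothiophen-2-yl)deca-4,8-dien-3-ol, via alkenylzirconocene chloride 11 (not isolated), via alkenyl(methyl)zinc 12 (not isolated)
Conditions: Cp2Zr(H)Cl (1.5 equiv), CH2Cl2, rt; Me2Zn, toluene, −65 °C; (+)-MIB (10 mol %), then 2, −30 to 0 °C; aq. NH4Cl
Reagents that add atoms: none
Why: Wipf hydrozirconation–transmetalation: syn H–Zr addition puts Zr on the methyl-bearing alkyne carbon after equilibration (E geometry, about 9:1 regiochemistry), Zr-to-Zn exchange gives an alkenylzinc that adds to the aldehyde but not to the epoxide, and the amino alcohol catalyst directs Re-face attack to set the (S)-carbinol at C1.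

Step 6
Reactants: 13 (3S,4E,8E)-4,8-dimethyl-1-(2-methyloxiran-2-yl)-10-(3-methyl-1,1-dioxo-2,5-dihydrothiophen-2-yl)deca-4,8-dien-3-ol
Product: 15 labda-8(17),13-diene-1α,18-diol 12,15-sulfone (sulfolene diol), via titanoxy C4 radical 14 (not isolated)
Conditions: Cp2TiCl2 (2.5 equiv), Mn dust (8 equiv), THF, rt, slow addition of 13 (0.01 M); aq. HCl
Reagents that add atoms: none
Why: Proposed new method: Cp2TiCl opens the 2,2-disubstituted epoxide homolytically to the tertiary C4 radical bearing CH2O–Ti (both epoxide epimers converge), which closes ring A by 6-endo attack on C5 through a chair that places the bulky CH2O–Ti group equatorial (C18 α) and the C1 C–O bond pseudo-axial (perpendicular to the alkene, which avoids A(1,2) strain with the C20 methyl and lowers the π* level for the nucleophilic radical), so that C1 alone fixes C4 and C5, after which the C10 radical closes ring B on C9 through a chair to the trans-decalin with the C9 substituent equatorial and the C8 radical is turned into the 8(17)-alkene by a second Cp2TiCl; the closest known reaction is the titanocene-mediated bicyclization of 2,3-epoxy polyprenes (Nugent–RajanBabu, Cuerva–Oltra), here started from a 1,1-disubstituted epoxide and steered by a remote carbinol.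

Step 7
Reactants: 16 oct-1-yne; 17 1,6-dibromohexane
Product: 19 1-bromotetradec-7-yne, via lithium oct-1-ynide 18 (not isolated)
Conditions: n-BuLi, THF, −78 °C; 17 (3 equiv), DMPU, 0 °C to rt
Reagents that add atoms: none
Why: SN2 alkylation of a lithium acetylide by a primary bromide, with mono-substitution enforced by the excess of dibromide.

Step 8
Reactants: 20 hex-5-ynoic acid; 19 1-bromotetradec-7-yne
Product: 22 icosa-5,13-diynoic acid, via dilithio hex-5-ynoate 21 (not isolated)
Conditions: n-BuLi (2.1 equiv), THF/HMPA, −78 to 0 °C; 19, rt; aq. HCl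
Reagents that add atoms: none
Why: The carboxylate–acetylide dianion is alkylated at carbon by the primary bromide (acetylide alkylation), which completes the unbranched C20 chain.

Step 9
Reactants: 22 icosa-5,13-diynoic acid
Product: 23 icosanoic acid
Conditions: H2 (1 atm), Pd/C, EtOAc, rt
Reagents that add atoms: none
Why: Heterogeneous catalytic hydrogenation saturates both alkynes and leaves the acid untouched.

Step 10
Reactants: 15 labda-8(17),13-diene-1α,18-diol 12,15-sulfone; 23 icosanoic acid
Product: 25 18-icosanoyloxy-12,15-sulfonyllabda-8(17),13-dien-1α-ol, via O-acylisourea 24 (not isolated)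
Conditions: DCC, DMAP (10 mol %), CH2Cl2, 0 °C
Reagents that add atoms: none
Why: Steglich esterification acylates the primary C18 hydroxyl much faster than the axial, neopentylic C1 hydroxyl.

Step 11
Reactants: 25 18-icosanoyloxy-12,15-sulfonyllabda-8(17),13-dien-1α-ol
Product: 26 18-icosanoyloxy-12,15-sulfonyllabda-8(17),13-dien-1-one
Conditions: Dess–Martin periodinane, NaHCO3, CH2Cl2, rt
Reagents that add atoms: none
Why: Dess–Martin oxidation removes the C1 relay centre after it has done its work and prepares C1 for hydride delivery from the α-face.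

Step 12
Reactants: 26 18-icosanoyloxy-12,15-sulfonyllabda-8(17),13-dien-1-one
Product: 28 18-icosanoyloxy-12,15-sulfonyllabd-13-ene-1β,8α-diol, via 8α-hydroperoxy ketone 27 (not isolated)
Conditions: Mn(dpm)3 (10 mol %), PhSiH3, O2 (1 atm), i-PrOH/CH2Cl2, 0 °C; then NaBH4, CeCl3·7H2O, MeOH, −20 °C
Reagents that add atoms: dioxygen, O=O
Why: Mukaiyama MHAT hydration gives the tertiary C8 radical by H-atom transfer to C17 (any 7-ene isomer from step 6 gives the same radical), O2 traps it from the α-face opposite the axial C20 methyl (8α-O, C17 β), and the Luche-type borohydride work-up reduces the peroxide and delivers hydride axially to C1 anti to the C20 methyl to give the equatorial 1β-alcohol.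

Step 13
Reactants: 28 18-icosanoyloxy-12,15-sulfonyllabd-13-ene-1β,8α-diol
Product: 30 1β-acetoxy-8α-hydroxylabda-12E,14-dien-18-yl icosanoate (CNP0288884.2), via 1β-acetate sulfolene 29 (not isolated)
Conditions: Ac2O (1.5 equiv), pyridine, DMAP (5 mol %), toluene, rt; MeOH quench; then 110 °C
Reagents that add atoms: acetic anhydride, CC(=O)OC(C)=O
Why: DMAP-catalysed acetylation takes the secondary 1β-hydroxyl but not the hindered tertiary C8 hydroxyl, and heating causes cheletropic extrusion of SO2 from the 2-substituted 3-sulfolene, whose disrotatory opening turns the C12 substituent outward and gives the 12E diene.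

## Compound list

1 | 4-methylpent-4-enal | C=C(C)CCC=O | starting material
2 | 3-(2-methyloxiran-2-yl)propanal (racemic) | O=CCCC1(C)CO1 | intermediate
3 | hepta-1,5-diyne | C#CCCC#CC | starting material
4 | dimethyl[(1E)-2-methylhept-1-en-5-yn-1-yl]alane | C[Al](C)/C=C(\C)CCC#CC | intermediate
5 | lithium butyl(dimethyl)[(1E)-2-methylhept-1-en-5-yn-1-yl]alanate | [Li+].CCCC[Al-](C)(C)/C=C(\C)CCC#CC | intermediate
6 | (2E)-3-methyloct-2-en-6-yn-1-ol | OC/C=C(\C)CCC#CC | intermediate
7 | (2E)-1-bromo-3-methyloct-2-en-6-yne | BrC/C=C(\C)CCC#CC | intermediate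
8 | 3-methyl-2,5-dihydrothiophene 1,1-dioxide (3-methyl-3-sulfolene) | CC1=CCS(=O)(=O)C1 | starting material
9 | 2-lithio-3-methyl-2,5-dihydrothiophene 1,1-dioxide | [Li]C1C(C)=CCS1(=O)=O | intermediate
10 | 3-methyl-2-[(2E)-3-methyloct-2-en-6-yn-1-yl]-2,5-dihydrothiophene 1,1-dioxide (racemic) | O=S1(=O)CC=C(C)C1C/C=C(\C)CCC#CC | intermediate
11 | chlorobis(cyclopentadienyl)[(2E,6E)-6-methyl-8-(3-methyl-1,1-dioxo-2,5-dihydrothiophen-2-yl)octa-2,6-dien-2-yl]zirconium | C/C(=C\CC/C(C)=C/CC1C(C)=CCS1(=O)=O)[Zr](Cl)(C1C=CC=C1)C1C=CC=C1 | intermediate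
12 | methyl[(2E,6E)-6-methyl-8-(3-methyl-1,1-dioxo-2,5-dihydrothiophen-2-yl)octa-2,6-dien-2-yl]zinc | C/C(=C\CC/C(C)=C/CC1C(C)=CCS1(=O)=O)[Zn]C | intermediate
13 | (3S,4E,8E)-4,8-dimethyl-1-(2-methyloxiran-2-yl)-10-(3-methyl-1,1-dioxo-2,5-dihydrothiophen-2-yl)deca-4,8-dien-3-ol (epimers at the oxirane and sulfolene carbons) | CC1(CC[C@H](O)/C(C)=C/CC/C(C)=C/CC2C(C)=CCS2(=O)=O)CO1 | intermediate
14 | tertiary C4 radical from 13 after epoxide opening, with CH2O–Ti(Cl)Cp2 on the radical carbon | C[C](CO[Ti](Cl)(C1C=CC=C1)C1C=CC=C1)CC[C@H](O)/C(C)=C/CC/C(C)=C/CC1C(C)=CCS1(=O)=O | intermediate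
15 | labda-8(17),13-diene-1α,18-diol 12,15-sulfone: trans-decalin with 1α-OH, 4α-CH2OH, 4β-CH3, 5α-H, 8(17)-methylene, 10β-CH3 and 9β-CH2-(3-methyl-3-sulfolen-2-yl) (C12 epimers) | O=S1(=O)CC=C(C)C1C[C@@H]1[C@@]2(C)[C@@H](O)CC[C@@](C)(CO)[C@@H]2CCC1=C | intermediate
16 | oct-1-yne | C#CCCCCCC | starting material
17 | 1,6-dibromohexane | BrCCCCCCBr | starting material
18 | lithium oct-1-yn-1-ide | [Li]C#CCCCCCC | intermediate
19 | 1-bromotetradec-7-yne | BrCCCCCCC#CCCCCCC | intermediate
20 | hex-5-ynoic acid | OC(=O)CCCC#C | starting material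
21 | lithium 6-lithiohex-5-ynoate | [Li]OC(=O)CCCC#C[Li] | intermediate
22 | icosa-5,13-diynoic acid | OC(=O)CCCC#CCCCCCCC#CCCCCCC | intermediate
23 | icosanoic acid | OC(=O)CCCCCCCCCCCCCCCCCCC | intermediate
24 | O-icosanoyl-N,N'-dicyclohexylisourea | C1CCCCC1NC(=NC1CCCCC1)OC(=O)CCCCCCCCCCCCCCCCCCC | intermediate
25 | 18-icosanoyloxy-12,15-sulfonyllabda-8(17),13-dien-1α-ol (C12 epimers) | O=S1(=O)CC=C(C)C1C[C@@H]1[C@@]2(C)[C@@H](O)CC[C@@](C)(COC(=O)CCCCCCCCCCCCCCCCCCC)[C@@H]2CCC1=C | intermediate
26 | 18-icosanoyloxy-12,15-sulfonyllabda-8(17),13-dien-1-one (C12 epimers) | O=S1(=O)CC=C(C)C1C[C@@H]1[C@@]2(C)C(=O)CC[C@@](C)(COC(=O)CCCCCCCCCCCCCCCCCCC)[C@@H]2CCC1=C | intermediate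
27 | 8α-hydroperoxy-18-icosanoyloxy-12,15-sulfonyllabd-13-en-1-one | O=S1(=O)CC=C(C)C1C[C@@H]1[C@@]2(C)C(=O)CC[C@@](C)(COC(=O)CCCCCCCCCCCCCCCCCCC)[C@@H]2CC[C@@]1(C)OO | intermediate
28 | 18-icosanoyloxy-12,15-sulfonyllabd-13-ene-1β,8α-diol (C12 epimers) | O=S1(=O)CC=C(C)C1C[C@@H]1[C@@]2(C)[C@H](O)CC[C@@](C)(COC(=O)CCCCCCCCCCCCCCCCCCC)[C@@H]2CC[C@@]1(C)O | intermediate
29 | 1β-acetoxy-18-icosanoyloxy-12,15-sulfonyllabd-13-en-8α-ol | O=S1(=O)CC=C(C)C1C[C@@H]1[C@@]2(C)[C@H](OC(C)=O)CC[C@@](C)(COC(=O)CCCCCCCCCCCCCCCCCCC)[C@@H]2CC[C@@]1(C)O | intermediate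
30 | 1β-acetoxy-8α-hydroxylabda-12E,14-dien-18-yl icosanoate (CNP0288884.2) | C=C/C(C)=C/C[C@@H]1[C@@]2(C)[C@H](OC(C)=O)CC[C@@](C)(COC(=O)CCCCCCCCCCCCCCCCCCC)[C@@H]2CC[C@@]1(C)O | target

## Step count and risks

Total steps: 13. Longest linear sequence: 9 (steps 2, 3, 4, 5, 6, 10, 11, 12, 13).

Most likely to fail, first: step 6. The sense and size of the relay from C1 (pseudo-axial carbinol) and the equatorial preference of CH2O–Ti at C4 are predicted, not precedented. The minor diastereomers must be removed at diol 15, because after step 11 they would become the enantiomer or the C4 epimer. Trapping of the β-oxygenated C10 radical by Cp2TiCl could also cut the cascade short. The fallback makes ring A by a catalyst-controlled Diels–Alder reaction and only ring B by a radical step. It sets out from 10: hydrozirconation to 11 and CuBr·SMe2-catalysed acylation with acetyl chloride give (3E,7E)-3,7-dimethyl-9-(3-methyl-1,1-dioxo-2,5-dihydrothiophen-2-yl)nona-3,7-dien-2-one F1. TIPSOTf/Et3N turns it into the 2-silyloxydiene F2. An exo-selective Diels–Alder reaction with methacrolein under Corey's triflimide-activated oxazaborolidine gives the ring A aldehyde F3, with C4 and C5 set by the catalyst. NaBH4 gives the primary alcohol F4, and DCC/DMAP with 23 gives the icosanoate F5. Oxidation of the silyl enol ether with (NH4)2Ce(NO3)6/NaHCO3 in MeCN generates the C10 α-keto radical, which closes ring B by 6-endo attack on C9; oxidation of the C8 radical and loss of a C17 proton bring the route back at ketone 26.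

Second: step 5. The aliphatic aldehyde may give modest enantioselectivity, the Lewis-acidic Zr and Zn species may damage the epoxide, and hydrozirconation of the 2-alkyne is only about 9:1 regioselective. The fallback sets C1 by reagent-controlled reduction instead of addition. It sets out from 10: hydrozirconation followed by I2 gives 2-[(2E,6E)-7-iodo-3-methylocta-2,6-dien-1-yl]-3-methyl-2,5-dihydrothiophene 1,1-dioxide F6. Nozaki–Hiyama–Kishi coupling (CrCl2, NiCl2 1 mol %, DMSO) with 2 gives the racemic carbinol F7, and Dess–Martin oxidation gives the enone F8. Reduction with (R)-Me-CBS oxazaborolidine and catecholborane comes back to the route at 13.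

Third: step 12. O2 capture at C8 may not be fully α-selective, the sulfolene alkene may compete for H-atom transfer, and hydride delivery at C1 is hindered by three axial hydrogens. The fallback replaces the radical hydration by an ionic one. It sets out from 26: Hg(OAc)2 in THF/H2O gives the 8α-hydroxy-17-(acetoxymercurio) ketone F9 by Markovnikov attack of water on the α-face. NaBH4/NaOH at 0 °C then removes mercury and reduces the C1 ketone in the same flask, coming back to the route at 28.

## Further compounds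

F1 | step 6 | (3E,7E)-3,7-dimethyl-9-(3-methyl-1,1-dioxo-2,5-dihydrothiophen-2-yl)nona-3,7-dien-2-one | CC(=O)/C(C)=C/CC/C(C)=C/CC1C(C)=CCS1(=O)=O
F2 | step 6 | 2-triisopropylsilyloxy diene from F1 (silyl dienol ether at C1–C2) | C=C(O[Si](C(C)C)(C(C)C)C(C)C)/C(C)=C/CC/C(C)=C/CC1C(C)=CCS1(=O)=O
F3 | step 6 | ring A aldehyde: 1-triisopropylsilyloxy-cyclohex-1(10)-ene with 10-CH3, 4β-CH3, 4α-CHO, 5α-H and the C6–C11 chain carrying the sulfolene | CC1=C(O[Si](C(C)C)(C(C)C)C(C)C)CC[C@@](C)(C=O)[C@@H]1CC/C(C)=C/CC1C(C)=CCS1(=O)=O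
F4 | step 6 | ring A primary alcohol (4α-CH2OH) from F3 | CC1=C(O[Si](C(C)C)(C(C)C)C(C)C)CC[C@@](C)(CO)[C@@H]1CC/C(C)=C/CC1C(C)=CCS1(=O)=O
F5 | step 6 | ring A icosanoate (4α-CH2O-icosanoyl) silyl enol ether | CC1=C(O[Si](C(C)C)(C(C)C)C(C)C)CC[C@@](C)(COC(=O)CCCCCCCCCCCCCCCCCCC)[C@@H]1CC/C(C)=C/CC1C(C)=CCS1(=O)=O
F6 | step 5 | 2-[(2E,6E)-7-iodo-3-methylocta-2,6-dien-1-yl]-3-methyl-2,5-dihydrothiophene 1,1-dioxide | C/C(I)=C\CC/C(C)=C/CC1C(C)=CCS1(=O)=O
F7 | step 5 | racemic carbinol (13 without configuration at C1) | CC1(CCC(O)/C(C)=C/CC/C(C)=C/CC2C(C)=CCS2(=O)=O)CO1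
F8 | step 5 | (4E,8E)-4,8-dimethyl-1-(2-methyloxiran-2-yl)-10-(3-methyl-1,1-dioxo-2,5-dihydrothiophen-2-yl)deca-4,8-dien-3-one | CC1(CCC(=O)/C(C)=C/CC/C(C)=C/CC2C(C)=CCS2(=O)=O)CO1
F9 | step 12 | 17-(acetoxymercurio)-8α-hydroxy-18-icosanoyloxy-12,15-sulfonyllabd-13-en-1-one | O=S1(=O)CC=C(C)C1C[C@@H]1[C@@]2(C)C(=O)CC[C@@](C)(COC(=O)CCCCCCCCCCCCCCCCCCC)[C@@H]2CC[C@@]1(C[Hg]OC(C)=O)O
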